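**Retrosynthetic overview**
1. Target 22 ⇐ diol-dione 21 (acetylation) ⇐ tetraol 20 (oxidation at C3/C22). The two tertiary carbinols have opposite sense and are made differently: C10 by equatorial MeMgBr addition to a ring ketone, C15 by methylenation and Markovnikov hydration of the other ring ketone.
2. The two ring ketones are told apart through their esters: tetracycle 14 carries a tert-butyl β-keto ester on one half (removed first) and a methyl β-keto ester on the other (masked as its enolate during the Grignard step).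
3. Key disconnection: 14 ⇐ acyclic tetraepoxide bis(silyl dienolate) 12 by a two-directional epoxide-opening cascade. All four rings form in one operation; on each arm the oxepane closes first (O–C2), then the cyclohexane (C11–C6 and C14–C19).
4. 12 ⇐ tetraepoxide 10 ⇐ tetraene 9 (fourfold Shi epoxidation) ⇐ mixed bis(β-keto ester) 7 + 2 geranyl bromide; 7 ⇐ methyl adipoyl chloride, Meldrum's acid, tert-butyl acetate.

Convention used below: locants C1–C24 follow the chain through both halves, C2 (CMe2)–C3 (C=O)–C4–C5–C6 (ring-fusion C–Me)–C7 (ring-fusion CH–O)–C8–C9–C10 (C(OAc)Me)–C11–C12–C13–C14–C15 (C(OAc)Me)–C16–C17–C18 (CH–O)–C19 (C–Me)–C20–C21–C22 (C=O)–C23 (CMe2); the left half of the target SMILES is C1–C12, and the target is (6S,7S,10R,11S,14S,15S,18S,19S).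

**Step 1**
Reactants: 1 methyl 6-chloro-6-oxohexanoate (methyl adipoyl chloride); 2 Meldrum's acid (2,2-dimethyl-1,3-dioxane-4,6-dione)
Product: 4 dimethyl 3-oxooctanedioate, via acyl Meldrum's acid 3 (not isolated)
Conditions: pyridine (2 equiv), CH2Cl2, 0 → 23 °C; then MeOH, reflux
Reagents that add atoms: methanol, CO
Why: C-acylation of Meldrum's acid and methanolysis of the adduct through the acylketene with loss of acetone and CO2 (Oikawa–Yonemitsu β-keto ester synthesis); no stereocentre is formed.

**Step 2**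
Reactants: 4 dimethyl 3-oxooctanedioate; 5 tert-butyl acetate
Product: 7 1-tert-butyl 10-methyl 3,8-dioxodecanedioate, via lithio tert-butyl acetate 6 (not isolated)
Conditions: LiN(i-Pr)2 (3.6 equiv), 5 (3.6 equiv), THF, −78 °C; add 4, −78 → −20 °C; aq. NH4Cl
Reagents that add atoms: none
Why: Crossed Claisen condensation; the first equivalent of 6 turns the β-keto ester of 4 into its inert enolate, so further 6 is acylated only by the remaining methyl ester, and no stereocentre is formed.

**Step 3**
Reactants: 7 1-tert-butyl 10-methyl 3,8-dioxodecanedioate; 8 geranyl bromide [(2E)-1-bromo-3,7-dimethylocta-2,6-diene, 2.1 equiv]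
Product: 9 1-tert-butyl 10-methyl 2,9-bis[(2E)-3,7-dimethylocta-2,6-dien-1-yl]-3,8-dioxodecanedioate (chain locants: CO2t-Bu on C9, ketones at C10 and C15, CO2Me on C16; C9/C16 both epimers)
Conditions: K2CO3 (3 equiv), acetone, 50 °C
Reagents that add atoms: none
Why: SN2 C-alkylation of the two doubly stabilised enolates by the allylic bromide (acetoacetic ester alkylation); the two new CH(CO2R) centres form without control and do not matter, because they become planar in step 5 and are lost in steps 7 and 9.

**Step 4**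
Reactants: 9 bis-geranylated diester
Product: 10 tetraepoxide of 9 with (3S), (6S,7S), (18S,19S) and (22S) oxiranes (C9/C16 as in 9)
Conditions: ent-Shi ketone (1,2:4,5-di-O-isopropylidene-β-L-erythro-2,3-hexodiulo-2,6-pyranose, from L-sorbose; 0.3 equiv per alkene), KHSO5, K2CO3, Bu4NHSO4, aq. Na2B4O7 buffer (pH 10.5), MeCN/CH2(OMe)2, −5 °C
Reagents that add atoms: potassium peroxymonosulfate, [K+].[O-]S(=O)(=O)OO
Why: Shi asymmetric epoxidation; the dioxirane of the L-series ketone delivers oxygen through a spiro transition state to the same face of each unactivated E-trisubstituted alkene, giving the (S)-configured epoxides and thereby fixing C7/C18 (retained later) and C6/C19 (inverted later) of the target.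

**Step 5**
Reactants: 10 tetraepoxide
Product: 12 bis(silyl dienolate) t-BuO(TMSO)C=C9–C10(OTMS)=C11H–C12H2–C13H2–C14H=C15(OTMS)–C16=C(OTMS)OMe with the four epoxides of 10, via bis(silyl enol ether) 11 (not isolated)
Conditions: TMSCl, Et3N, CH2Cl2, 0 → 23 °C; filter; LiN(i-Pr)2 (2.2 equiv), THF, −78 °C; TMSCl
Reagents that add atoms: chlorotrimethylsilane, C[Si](C)(C)Cl
Why: Chan-type 1,3-bis(silyloxy)-1,3-diene synthesis: O-silylation of each β-keto ester, then kinetic γ-deprotonation (only C11 and C14 are activated) and O-silylation of the ester dienolate; C9/C16 become planar and C11/C14 become the nucleophilic termini.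

**Step 6 (key step)**
Reactants: 12 bis(silyl dienolate)
Product: 14 tetracyclic bis(β-keto ester) diol (3S,6S,7S,11S,14S,18S,19S,22S; two trans-fused 3-hydroxy-2,2-dimethyloxepane/cyclohexanone bicycles joined through C12–C13; CO2t-Bu on C9 and CO2Me on C16 as epimer/enol mixtures), via tetrasilyl cascade product 13 (not isolated)
Conditions: TMSOTf (0.3 equiv), 2,6-di-tert-butyl-4-methylpyridine (0.5 equiv), CH2Cl2 (2 mM), −78 °C; then 1 M HCl, THF, 0 °C
Reagents that add atoms: none
Why: Proposed new method: TMSOTf silylates each terminal epoxide, the neighbouring 6,7- (18,19-) epoxide oxygen opens it at the tertiary carbon C2 (C23) to a bicyclic epoxonium ion, and the dienolate terminus C11 (C14) attacks the tertiary carbon C6 (C19) anti to the oxonium oxygen through a chair, so that retention at C7/C18 and inversion at C6/C19 give the trans-fused oxepane–cyclohexane with the ring-fusion methyl anti to the ring-fusion hydrogen, while loss of Me3Si+ regenerates TMSOTf and the two independent arms close four rings in one operation; C11/C14 are α to the regenerated ketones and settle in the equatorial (required) configuration; the closest known reaction types are the silyl triflate-promoted tandem oxa-/carbacyclisation of 1,5-diepoxides terminated by ketone enol silanes and the Lewis acid-mediated γ-alkylation of 1,3-bis(silyloxy)dienes by epoxides.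

**Step 7**
Reactants: 14 tetracyclic bis(β-keto ester) diol
Product: 16 tetracyclic C10 ketone with the C16 methyl ester kept (3S,6S,7S,11S,14S,18S,19S,22S), via β-keto acid 15 (not isolated)
Conditions: TFA/CH2Cl2 (1:4), 0 °C; evaporate; PhMe, 70 °C; then K2CO3 (cat.), MeOH, 23 °C
Reagents that add atoms: none
Why: Acidolysis of the tert-butyl ester (loss of isobutene) and decarboxylation of the β-keto acid through a six-membered transition state leave the methyl β-keto ester untouched; no stereocentre is formed, and the final base treatment equilibrates C11 (α to the ketone) to the equatorial side chain.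

**Step 8**
Reactants: 16 tetracyclic C10 ketone
Product: 17 (10R)-tertiary alcohol: C10 bears an equatorial CH3 and an axial OH cis to the C6 methyl; C15 ketone/C16 methyl ester unchanged
Conditions: MeMgBr (8 equiv), CeCl3 (3 equiv), THF, −78 → 0 °C; aq. NH4Cl
Reagents that add atoms: methylmagnesium bromide, C[Mg]Br
Why: 1,2-Addition of the organometallic to the only free ketone, since the first equivalents convert the β-keto ester into its unreactive enolate and the hydroxyls into alkoxides; the methyl group enters C10 along the equatorial trajectory because the axial face is blocked by the syn-axial C6 methyl, which gives the axial alcohol (10R).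

**Step 9**
Reactants: 17 (10R)-tertiary alcohol
Product: 18 C15 ketone (C16 ester removed; 10R, triol)
Conditions: LiCl (5 equiv), DMSO/H2O (20:1), 140 °C; then K2CO3 (cat.), MeOH, 23 °C
Reagents that add atoms: none
Why: Krapcho dealkoxycarbonylation (chloride attacks the ester methyl group, the carboxylate loses CO2, the enolate is protonated); no stereocentre is formed and C14 (α to the new ketone) equilibrates to the equatorial side chain.

**Step 10**
Reactants: 18 C15 ketone
Product: 19 C15 exocyclic methylene compound (10R, triol)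
Conditions: Ph3PCH3Br (8 equiv), KOt-Bu (8 equiv), PhMe, 90 °C
Reagents that add atoms: methyltriphenylphosphonium bromide, C[P+](c1ccccc1)(c1ccccc1)c1ccccc1.[Br-]
Why: Wittig methylenation of the hindered ring ketone with excess ylide at elevated temperature, the hydroxyls being carried as potassium alkoxides; no stereocentre is formed and C14 stays in its thermodynamically preferred configuration.

**Step 11**
Reactants: 19 C15 exocyclic methylene compound
Product: 20 tetraol with a (15S)-tertiary alcohol: C15 bears an axial CH3 cis to the C19 methyl and an equatorial OH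
Conditions: Co(acac)2 (0.2 equiv), PhSiH3 (4 equiv), O2 (1 atm), i-PrOH/THF, 23 °C
Reagents that add atoms: dioxygen, O=O
Why: Mukaiyama hydration (hydrogen-atom transfer to the CH2 terminus, capture of the tertiary C15 radical by O2, reduction of the peroxide); O2 approaches on the equatorial face, away from the syn-axial C19 methyl, which gives the equatorial alcohol (15S).

**Step 12**
Reactants: 20 tetraol
Product: 21 3,22-dione 10,15-diol (6S,7S,10R,11S,14S,15S,18S,19S)
Conditions: Dess–Martin periodinane (3 equiv), CH2Cl2, 23 °C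
Reagents that add atoms: none
Why: Dess–Martin oxidation of the two secondary carbinols to the oxepanones; the tertiary alcohols cannot be oxidised and no stereocentre of the target is touched.

**Step 13**
Reactants: 21 3,22-dione 10,15-diol
Product: 22 target diacetate
Conditions: Ac2O (10 equiv), DMAP (2 equiv), Et3N, PhMe, 80 °C
Reagents that add atoms: acetic anhydride, CC(=O)OC(C)=O
Why: DMAP-catalysed acylation (N-acetylpyridinium) of both tertiary alcohols; the C–O bonds at C10 and C15 are not broken, so their configurations are kept.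

**Compound list**
1 | methyl 6-chloro-6-oxohexanoate | COC(=O)CCCCC(Cl)=O | starting material
2 | Meldrum's acid | CC1(C)OC(=O)CC(=O)O1 | starting material
3 | methyl 6-(2,2-dimethyl-4,6-dioxo-1,3-dioxan-5-yl)-6-oxohexanoate (acyl Meldrum's acid) | COC(=O)CCCCC(=O)C1C(=O)OC(C)(C)OC1=O | intermediate
4 | dimethyl 3-oxooctanedioate | COC(=O)CC(=O)CCCCC(=O)OC | intermediate
5 | tert-butyl acetate | CC(=O)OC(C)(C)C | starting material
6 | lithium enolate of tert-butyl acetate | [Li]OC(=C)OC(C)(C)C | intermediate
7 | 1-tert-butyl 10-methyl 3,8-dioxodecanedioate | COC(=O)CC(=O)CCCCC(=O)CC(=O)OC(C)(C)C | intermediate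
8 | geranyl bromide | BrC/C=C(\C)CCC=C(C)C | starting material
9 | 1-tert-butyl 10-methyl 2,9-digeranyl-3,8-dioxodecanedioate | CC(C)(C)OC(=O)C(C/C=C(\C)CCC=C(C)C)C(=O)CCCCC(=O)C(C/C=C(\C)CCC=C(C)C)C(=O)OC | intermediate
10 | (3S,6S,7S,18S,19S,22S)-tetraepoxide of 9 | CC(C)(C)OC(=O)C(C[C@@H]1O[C@@]1(C)CC[C@@H]1OC1(C)C)C(=O)CCCCC(=O)C(C[C@@H]1O[C@@]1(C)CC[C@@H]1OC1(C)C)C(=O)OC | intermediate
11 | bis(trimethylsilyl enol ether) of 10 | CC(C)(C)OC(=O)C(C[C@@H]1O[C@@]1(C)CC[C@@H]1OC1(C)C)=C(O[Si](C)(C)C)CCCCC(O[Si](C)(C)C)=C(C[C@@H]1O[C@@]1(C)CC[C@@H]1OC1(C)C)C(=O)OC | intermediate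
12 | tetraepoxy bis[1-alkoxy-1,3-bis(trimethylsilyloxy)-1,3-diene] | CC(C)(C)OC(O[Si](C)(C)C)=C(C[C@@H]1O[C@@]1(C)CC[C@@H]1OC1(C)C)C(O[Si](C)(C)C)=CCCC=C(O[Si](C)(C)C)C(C[C@@H]1O[C@@]1(C)CC[C@@H]1OC1(C)C)=C(O[Si](C)(C)C)OC | intermediate
13 | tetracyclic bis(TMS ether) bis(TMS enol ether) | C[Si](C)(C)OC1=C(C(=O)OC(C)(C)C)C[C@@H]2OC(C)(C)[C@@H](O[Si](C)(C)C)CC[C@@]2(C)[C@@H]1CC[C@H]1[C@]2(C)CC[C@H](O[Si](C)(C)C)C(C)(C)O[C@H]2CC(C(=O)OC)=C1O[Si](C)(C)C | intermediate
14 | tetracyclic bis(β-keto ester) diol | O=C1C(C(=O)OC(C)(C)C)C[C@@H]2OC(C)(C)[C@@H](O)CC[C@@]2(C)[C@@H]1CC[C@H]1[C@]2(C)CC[C@H](O)C(C)(C)O[C@H]2CC(C(=O)OC)C1=O | intermediate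
15 | tetracyclic β-keto acid | O=C1C(C(O)=O)C[C@@H]2OC(C)(C)[C@@H](O)CC[C@@]2(C)[C@@H]1CC[C@H]1[C@]2(C)CC[C@H](O)C(C)(C)O[C@H]2CC(C(=O)OC)C1=O | intermediate
16 | tetracyclic C10 ketone, C16 methyl ester | O=C1CC[C@@H]2OC(C)(C)[C@@H](O)CC[C@@]2(C)[C@@H]1CC[C@H]1[C@]2(C)CC[C@H](O)C(C)(C)O[C@H]2CC(C(=O)OC)C1=O | intermediate
17 | (10R)-tertiary alcohol, C16 methyl ester | O[C@]1(C)CC[C@@H]2OC(C)(C)[C@@H](O)CC[C@@]2(C)[C@@H]1CC[C@H]1[C@]2(C)CC[C@H](O)C(C)(C)O[C@H]2CC(C(=O)OC)C1=O | intermediate
18 | (10R)-triol C15 ketone | O[C@]1(C)CC[C@@H]2OC(C)(C)[C@@H](O)CC[C@@]2(C)[C@@H]1CC[C@H]1[C@]2(C)CC[C@H](O)C(C)(C)O[C@H]2CCC1=O | intermediate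
19 | (10R)-triol with C15 exocyclic methylene | O[C@]1(C)CC[C@@H]2OC(C)(C)[C@@H](O)CC[C@@]2(C)[C@@H]1CC[C@H]1[C@]2(C)CC[C@H](O)C(C)(C)O[C@H]2CCC1=C | intermediate
20 | (10R,15S)-tetraol | O[C@]1(C)CC[C@@H]2OC(C)(C)[C@@H](O)CC[C@@]2(C)[C@@H]1CC[C@H]1[C@]2(C)CC[C@H](O)C(C)(C)O[C@H]2CC[C@]1(C)O | intermediate
21 | (10R,15S)-10,15-diol 3,22-dione | O[C@]1(C)CC[C@@H]2OC(C)(C)C(=O)CC[C@@]2(C)[C@@H]1CC[C@H]1[C@]2(C)CCC(=O)C(C)(C)O[C@H]2CC[C@]1(C)O | intermediate
22 | CNP0325605.1 | CC(=O)O[C@]1(C)CC[C@@H]2OC(C)(C)C(=O)CC[C@@]2(C)[C@@H]1CC[C@H]1[C@]2(C)CCC(=O)C(C)(C)O[C@H]2CC[C@]1(C)OC(C)=O | target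

**Totals**
Total step count: 13. Longest linear sequence: 13 steps (1 → 22); 2, 5 and 8 enter directly as commercial materials.

**Three steps most likely to fail, each with a fallback**

Step 6 (four-ring cascade). The doubly silylated dienolates may lose silicon before they trap the epoxonium ions, or close through oxygen. The fallback gives up the ester-based regiocontrol and uses plain ketone enol silanes, the terminator class for which this kind of cascade is established. It sets out from 8 and comes back at 18. Geranyl bromide 8 alkylates the dianion of dimethyl (2-oxopropyl)phosphonate (NaH, then n-BuLi, THF) at the methyl group to give the β-keto phosphonate F1. Shi epoxidation as in step 4 gives the bis-epoxide F2. A double Horner–Wadsworth–Emmons reaction of two molecules of F2 with glyoxal (K2CO3, aq. THF) gives the (E,E)-dienedione F3. Twofold 1,4-hydrosilylation (Et3SiH, RhCl(PPh3)3, PhH) gives the bis(triethylsilyl enol ether) F4, whose enol double bonds are fixed at C10=C11 and C14=C15 by the position of the former enones. The same TMSOTf cascade and acidic work-up give the C2-symmetric diketone diol F5. Addition of MeMgBr/CeCl3 limited to one ketone (the two hydroxyls are first converted to alkoxides) gives 18. This last step is statistical; unreacted F5 is recycled.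

Step 4 (fourfold Shi epoxidation beside two β-keto esters). The enolisable keto esters may be hydroxylated by the dioxirane at pH 10.5. The fallback masks them and sets out from 9, coming back at 10. Ac2O, Et3N and DMAP convert 9 into the bis(enol acetate) F6, whose conjugated, acylated enol double bonds are poor dioxirane substrates. The Shi epoxidation then gives the tetraepoxy bis(enol acetate) F7, and K2CO3 in MeOH at 0 °C removes the acetyl groups to give 10.

Step 11 (facial selectivity of the radical hydration). If O2 capture at C15 is not selective, the fallback uses a polar route instead; it sets out from 19 and comes back at 20. mCPBA (NaHCO3, CH2Cl2, 0 °C) epoxidises the exocyclic alkene from the equatorial face, away from the syn-axial C19 methyl, to give the spiro-epoxide F8. LiAlH4 (THF, 0 °C) opens it at the CH2 group, which becomes the axial methyl and leaves the equatorial C15 hydroxyl of 20.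

**Further compounds**
F1 | step 6 | dimethyl [(5E)-6,10-dimethyl-2-oxoundeca-5,9-dien-1-yl]phosphonate | COP(=O)(OC)CC(=O)CC/C=C(\C)CCC=C(C)C
F2 | step 6 | (5S,6S,9S)-bis-epoxide of F1 | COP(=O)(OC)CC(=O)CC[C@@H]1O[C@@]1(C)CC[C@@H]1OC1(C)C
F3 | step 6 | tetraepoxy (11E,13E)-diene-10,15-dione | O=C(CC[C@@H]1O[C@@]1(C)CC[C@@H]1OC1(C)C)/C=C/C=C/C(=O)CC[C@@H]1O[C@@]1(C)CC[C@@H]1OC1(C)C
F4 | step 6 | tetraepoxy bis(triethylsilyl enol ether) | CC[Si](CC)(CC)OC(CC[C@@H]1O[C@@]1(C)CC[C@@H]1OC1(C)C)=CCCC=C(O[Si](CC)(CC)CC)CC[C@@H]1O[C@@]1(C)CC[C@@H]1OC1(C)C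
F5 | step 6 | C2-symmetric tetracyclic 10,15-diketone 3,22-diol | O=C1CC[C@@H]2OC(C)(C)[C@@H](O)CC[C@@]2(C)[C@@H]1CC[C@H]1[C@]2(C)CC[C@H](O)C(C)(C)O[C@H]2CCC1=O
F6 | step 4 | bis(enol acetate) of 9 | CC(=O)OC(CCCCC(OC(C)=O)=C(C/C=C(\C)CCC=C(C)C)C(=O)OC)=C(C/C=C(\C)CCC=C(C)C)C(=O)OC(C)(C)C
F7 | step 4 | tetraepoxy bis(enol acetate) | CC(=O)OC(CCCCC(OC(C)=O)=C(C[C@@H]1O[C@@]1(C)CC[C@@H]1OC1(C)C)C(=O)OC)=C(C[C@@H]1O[C@@]1(C)CC[C@@H]1OC1(C)C)C(=O)OC(C)(C)C
F8 | step 11 | (10R)-triol C15 spiro-epoxide | O[C@]1(C)CC[C@@H]2OC(C)(C)[C@@H](O)CC[C@@]2(C)[C@@H]1CC[C@H]1[C@]2(C)CC[C@H](O)C(C)(C)O[C@H]2CC[C@@]13CO3
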